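## Retrosynthetic overview

1. Ring numbering used throughout: C1 is the quaternary carbon (CH3 and 4-methylpent-3-enyl), C2=C3 (Z), C4 (O-senecioyl), C5(CH3)–C6 oxirane, C7 (OH), C8 (C=O), C9(CH2OH)=C10 (Z), C11 (CH2). The enabling feature is that, in the eleven-membered ring, the fully substituted sp3 carbon C1 is bonded directly to the cis CH=CH unit C2=C3. This is the retron of a Zweifel olefination of a tertiary boronate.
2. Key disconnection C1–C2: a boron atom is placed between C1 and C2. The ring first closes at boron to a twelve-membered cyclic alkenylboronate (a temporary ring). It then contracts by an iodine-triggered 1,2-metallate shift and boron–iodine elimination. The precursor is an open chain with an E-iodoalkene at C2 and a pinacol boronate at C1.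
3. The open chain is cut at C8–C9 (Nozaki–Hiyama–Kishi union). Fragment A (C9–C11, C1, side chain) comes from methyl geranate by enantioselective β-borylation and Z-iodo-olefination. Fragment B (C2–C8) comes from (R)-glyceraldehyde acetonide by Wittig reaction, catalytic asymmetric alkynylation and hydroxyl-directed epoxidation.
4. Order of ring formation: oxirane (step 11), then the twelve-membered boracycle and the eleven-membered carbocycle (both in step 17). The endgame is C8 oxidation, C4 acylation and desilylation.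

Key step: step 17

Assumption: the ligand antipode written for step 7 and the ketone antipode in the fallback to step 11 are those expected to give the drawn configurations; both antipodes of each are available, and the other one would be used if the sense of induction proved opposite. The ligand of step 1 is also available as both antipodes, and whichever gives the R boronate 2 is meant.

## Route

Step 1
Reactants: 1 methyl geranate
Product: 2 methyl (3R)-3,7-dimethyl-3-(pinacolatoboryl)oct-6-enoate
Conditions: B2pin2, CuCl (5 mol %), NaOt-Bu (10 mol %), Me-DuPhos (6 mol %, the antipode that gives 2), MeOH (2 equiv), THF, rt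
Reagents that add atoms: bis(pinacolato)diboron, CC1(C)OB(OC1(C)C)B1OC(C)(C)C(C)(C)O1
Why: Copper-catalysed enantioselective conjugate borylation of a β,β-disubstituted enoate: the bisphosphine–copper boryl adds to one face of the E C2=C3 bond, methanol protonates the copper enolate, and the ligand thereby sets the boron-bearing tertiary centre (future C1) as R.

Step 2
Reactants: 2 methyl (3R)-3,7-dimethyl-3-(pinacolatoboryl)oct-6-enoate
Product: 3 (3R)-3,7-dimethyl-3-(pinacolatoboryl)oct-6-enal
Conditions: i-Bu2AlH (1.1 equiv), CH2Cl2, −78 °C; aq. potassium sodium tartrate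
Reagents that add atoms: none
Why: Partial reduction of an ester with i-Bu2AlH stops at the aluminium hemiacetal at −78 °C, the hindered tertiary pinacol boronate is inert to the hydride, and the stereocentre is not touched.

Step 3
Reactants: 3 (3R)-3,7-dimethyl-3-(pinacolatoboryl)oct-6-enal; 4 ethyl (triphenylphosphoranylidene)acetate
Product: 6 ethyl (2Z,5R)-2-iodo-5,9-dimethyl-5-(pinacolatoboryl)deca-2,8-dienoate, via iodo ylide 5 (not isolated)
Conditions: 4, NIS, CH2Cl2, −20 °C; then 3, −20 °C to rt
Reagents that add atoms: N-iodosuccinimide, O=C1CCC(=O)N1I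
Why: Wittig olefination with a stabilised α-iodo ylide made in the flask by iodination of 4 (the succinimide anion removes the remaining proton): as with stabilised ylides in general, the chain ends up trans to the ester and hence cis to iodine, which fixes the Z geometry that becomes C9=C10.

Step 4
Reactants: 6 ethyl (2Z,5R)-2-iodo-5,9-dimethyl-5-(pinacolatoboryl)deca-2,8-dienoate
Product: 7 (2Z,5R)-2-iodo-5,9-dimethyl-5-(pinacolatoboryl)deca-2,8-dien-1-ol
Conditions: i-Bu2AlH (2.3 equiv), CH2Cl2, −78 °C; aq. potassium sodium tartrate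
Reagents that add atoms: none
Why: 1,2-Reduction of the enoate to the allylic alcohol with i-Bu2AlH leaves the C–I bond, the alkene geometry and the boronate unchanged.

Step 5
Reactants: 7 (2Z,5R)-2-iodo-5,9-dimethyl-5-(pinacolatoboryl)deca-2,8-dien-1-ol
Product: 8 fragment A (tert-butyldimethylsilyl ether of 7)
Conditions: TBSCl, imidazole, DMF, rt
Reagents that add atoms: tert-butyldimethylsilyl chloride, CC(C)(C)[Si](C)(C)Cl
Why: Standard silylation of a primary alcohol masks the future C9 hydroxymethyl group until the last step.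

Step 6
Reactants: 9 (R)-glyceraldehyde acetonide; 10 2-(triphenylphosphoranylidene)propanal
Product: 11 (2E)-3-[(4S)-2,2-dimethyl-1,3-dioxolan-4-yl]-2-methylprop-2-enal
Conditions: toluene, 80 °C
Reagents that add atoms: none
Why: Wittig olefination with a stabilised formyl ylide is E-selective and needs no added base, so the α-alkoxy stereocentre of 9 (future C7) should not epimerise.

Step 7
Reactants: 11 (2E)-3-[(4S)-2,2-dimethyl-1,3-dioxolan-4-yl]-2-methylprop-2-enal; 12 trimethylsilylacetylene
Product: 13 (3S,4E)-5-[(4S)-2,2-dimethyl-1,3-dioxolan-4-yl]-4-methyl-1-(trimethylsilyl)pent-4-en-1-yn-3-ol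
Conditions: Me2Zn, (R,R)-ProPhenol (10 mol %), Ph3P=O (20 mol %), toluene, 4 °C
Reagents that add atoms: none
Why: Catalytic enantioselective alkynylation of an enal by an alkynylzinc bound to the dinuclear zinc–ProPhenol complex: the catalyst selects the aldehyde face and sets C4, the distant C7 centre having little say.

Step 8
Reactants: 13 (3S,4E)-5-[(4S)-2,2-dimethyl-1,3-dioxolan-4-yl]-4-methyl-1-(trimethylsilyl)pent-4-en-1-yn-3-ol
Product: 15 (4S)-4-{(1E,3R)-3-[(4-methoxybenzyl)oxy]-2-methylpent-1-en-4-yn-1-yl}-2,2-dimethyl-1,3-dioxolane, via silylalkyne ether 14 (not isolated)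
Conditions: NaH, PMBCl, Bu4NI (cat.), THF–DMF, 0 °C to rt; then K2CO3 (cat.), MeOH, rt
Reagents that add atoms: 4-methoxybenzyl chloride, COc1ccc(CCl)cc1
Why: Williamson etherification of the sodium alkoxide, followed in the same flask by base-catalysed methanolysis of the C(sp)–Si bond; no stereocentre is involved (the descriptor at C4 changes only because the priorities change).

Step 9
Reactants: 15 (4S)-4-{(1E,3R)-3-[(4-methoxybenzyl)oxy]-2-methylpent-1-en-4-yn-1-yl}-2,2-dimethyl-1,3-dioxolane
Product: 16 (2S,3E,5R)-5-[(4-methoxybenzyl)oxy]-4-methylhept-3-en-6-yne-1,2-diol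
Conditions: AcOH–H2O, rt
Reagents that add atoms: none
Why: Acid-catalysed hydrolysis of the terminal acetonide frees the C7 and C8 hydroxyl groups before any oxirane is present, and the benzylic ether should survive dilute acetic acid.

Step 10
Reactants: 16 (2S,3E,5R)-5-[(4-methoxybenzyl)oxy]-4-methylhept-3-en-6-yne-1,2-diol
Product: 17 (2S,3E,5R)-5-[(4-methoxybenzyl)oxy]-4-methyl-1-(triethylsilyloxy)hept-3-en-6-yn-2-ol
Conditions: TESCl (1 equiv), imidazole, CH2Cl2, −20 °C
Reagents that add atoms: chlorotriethylsilane, CC[Si](Cl)(CC)CC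
Why: Rate-controlled silylation selects the primary C8 hydroxyl over the secondary allylic one, so that the C7 hydroxyl alone stays free to direct the next step.

Step 11
Reactants: 17 (2S,3E,5R)-5-[(4-methoxybenzyl)oxy]-4-methyl-1-(triethylsilyloxy)hept-3-en-6-yn-2-ol
Product: 18 (1R)-1-{(2S,3S)-3-[(1R)-1-[(4-methoxybenzyl)oxy]prop-2-yn-1-yl]-3-methyloxiran-2-yl}-2-(triethylsilyloxy)ethan-1-ol
Conditions: mCPBA, CH2Cl2, −20 to 0 °C
Reagents that add atoms: 3-chloroperoxybenzoic acid, O=C(OO)c1cccc(Cl)c1
Why: Hydroxyl-directed peracid epoxidation under allylic 1,3-strain control: the C5 methyl group cis to C7 holds the C7–H bond in the alkene plane, the peracid hydrogen-bonded to the C7 hydroxyl attacks the face on which that hydroxyl lies, and the threo epoxy alcohol with C5 (S) and C6 (S) should result, the alkyne and the arene being inert.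

Step 12
Reactants: 18 (1R)-1-{(2S,3S)-3-[(1R)-1-[(4-methoxybenzyl)oxy]prop-2-yn-1-yl]-3-methyloxiran-2-yl}-2-(triethylsilyloxy)ethan-1-ol
Product: 19 C7 tert-butyldimethylsilyl ether of 18
Conditions: TBSOTf, 2,6-lutidine, CH2Cl2, −78 °C
Reagents that add atoms: tert-butyldimethylsilyl trifluoromethanesulfonate, CC(C)(C)[Si](C)(C)OS(=O)(=O)C(F)(F)F
Why: Silylation of the hindered secondary alcohol with the silyl triflate at low temperature, in the presence of a non-nucleophilic base, leaves the oxirane closed.

Step 13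
Reactants: 19 C7 tert-butyldimethylsilyl ether of 18
Product: 20 fragment B (C8 aldehyde)
Conditions: (COCl)2, DMSO, CH2Cl2, −78 to −40 °C; Et3N, −78 °C to rt
Reagents that add atoms: none
Why: Swern oxidation applied directly to the bis-silyl ether: the activated sulfonium salt cleaves and oxidises only the unhindered primary triethylsilyl ether, which gives the α-silyloxy aldehyde without a separate deprotection and without acid.

Step 14
Reactants: 8 fragment A; 20 fragment B
Product: 21 open-chain C8 allylic alcohol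
Conditions: CrCl2 (4 equiv), NiCl2 (1 mol %), DMSO–THF, rt
Reagents that add atoms: none
Why: Nozaki–Hiyama–Kishi coupling: nickel-catalysed formation of the alkenylchromium species from the iodoalkene with retention of geometry, and its chemoselective addition to the aldehyde, tolerate boronate, oxirane, alkyne and silyl ethers; both C8 epimers may form and are carried on together because C8 becomes a ketone in step 18.

Step 15
Reactants: 21 open-chain C8 allylic alcohol
Product: 22 C8 trimethylsilyl ether of 21
Conditions: TMSCl, imidazole, CH2Cl2, 0 °C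
Reagents that add atoms: chlorotrimethylsilane, C[Si](C)(C)Cl
Why: Trimethylsilylation gives a cover for the C8 hydroxyl that withstands organolithium reagents at low temperature but falls off in methanolic methoxide at the end of step 17.

Step 16
Reactants: 22 C8 trimethylsilyl ether of 21
Product: 24 open-chain (E)-C2-iodoalkene C1-boronate, via alkenylzirconocene 23 (not isolated)
Conditions: Cp2Zr(H)Cl, THF, rt; I2, 0 °C
Reagents that add atoms: iodine, [I][I]
Why: Hydrozirconation–iodination: syn addition of Zr–H places zirconium on the terminal carbon of the only alkyne much faster than it touches the trisubstituted alkenes, and iodinolysis with retention gives the E-iodoalkene.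

Step 17
Reactants: 24 open-chain (E)-C2-iodoalkene C1-boronate
Product: 29 eleven-membered carbocycle bearing free C8 hydroxyl, via alkenyllithium 25 (not isolated), via cyclic lithium boronate 26 (not isolated), via iodo boronate 27 (not isolated), via trimethylsilyl ether 28 (not isolated)
Conditions: t-BuLi (2.1 equiv), THF–Et2O, 1 mM, −78 °C, then −78 to −20 °C; I2, THF, −78 °C; NaOMe, MeOH, −78 °C to rt
Reagents that add atoms: none
Why: Proposed new method: iodine–lithium exchange (faster than attack of t-BuLi on the hindered boronate) gives the E-alkenyllithium 25, whose only reachable electrophile is the vacant boron orbital at the other chain end, so that at high dilution it closes the twelve-membered cyclic boronate 26; iodine then adds to the electron-rich C2=C3 bond of 26, C1 migrates from boron to C2 anti to the iodonium (ring contraction from twelve to eleven members, giving 27), and methoxide triggers anti elimination of boron and iodide. The closest known reaction type is the Zweifel olefination of enantioenriched tertiary pinacol boronates with alkenyllithiums, which is also known intramolecularly for five-membered rings; what is new is its use as a boron-templated medium-ring contraction. Mode of closure: the temporary ring closes by addition of an sp2 carbanion to boron (C2–B bond, no stereoelectronic limit on ring size), and the carbocycle closes by a suprafacial 1,2-metallate shift inside that ring, so that the entropically hard C–C closure becomes a migration over one atom. No new stereocentre survives: C1 keeps its configuration because the migrating carbon shifts with retention (R boronate to S quaternary carbon by change of priorities only), and the Z geometry of C2=C3 follows from anti migration plus anti elimination on an E-alkenylboronate whichever face iodine takes. The step needs cyclisation over oligomerisation, which is secured by the dilution, by the E geometry that forbids attack of C2 on any nearer group in a small ring, and by the bends of the trans-oxirane and the Z C9=C10 alkene; it also needs iodine to choose the boronate alkene over the two other C=C bonds, which the negative charge of 26 secures. Methoxide in methanol finally removes the labile trimethylsilyl ether of 28 and frees the C8 hydroxyl of 29 for the next step.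

Step 18
Reactants: 29 eleven-membered carbocycle bearing free C8 hydroxyl
Product: 30 macrocyclic C8 enone
Conditions: Dess–Martin periodinane, CH2Cl2, 0 °C to rt
Reagents that add atoms: none
Why: Dess–Martin oxidation of the allylic alcohol merges both C8 epimers into one Z-enone under conditions that should neither epimerise C7 nor isomerise C9=C10.

Step 19
Reactants: 30 macrocyclic C8 enone
Product: 31 macrocyclic C4 alcohol
Conditions: DDQ, CH2Cl2–pH 7 buffer, 0 °C
Reagents that add atoms: none
Why: Oxidative cleavage of the 4-methoxybenzyl ether by DDQ (hydride abstraction, then hydrolysis of the oxocarbenium ion) frees only the C4 hydroxyl, the silyl ethers being inert.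

Step 20
Reactants: 31 macrocyclic C4 alcohol; 32 3-methylbut-2-enoyl chloride
Product: 33 C4 senecioate bis(silyl ether)
Conditions: pyridine, DMAP (cat.), CH2Cl2, 0 °C to rt
Reagents that add atoms: none
Why: DMAP-catalysed acylation of the only free hydroxyl; pyridine instead of a trialkylamine limits vinylketene formation and thus deconjugation of the senecioyl group.

Step 21
Reactants: 33 C4 senecioate bis(silyl ether)
Product: 34 CNP0163063.1
Conditions: HF·pyridine, pyridine, THF, 0 °C to rt
Reagents that add atoms: none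
Why: Fluoride-mediated cleavage of both silyl ethers under buffered, weakly acidic conditions spares the oxirane, the ester and the α-hydroxy enone, and avoids base-induced epoxide migration at C7.

## Compound list

1 | methyl geranate, methyl (2E)-3,7-dimethylocta-2,6-dienoate | CC(C)=CCC/C(C)=C/C(=O)OC | starting material
2 | methyl (3R)-3,7-dimethyl-3-(4,4,5,5-tetramethyl-1,3,2-dioxaborolan-2-yl)oct-6-enoate | CC(C)=CCC[C@](CC(=O)OC)(C)B1OC(C)(C)C(C)(C)O1 | intermediate
3 | (3R)-3,7-dimethyl-3-(pinacolatoboryl)oct-6-enal | CC(C)=CCC[C@](CC=O)(C)B1OC(C)(C)C(C)(C)O1 | intermediate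
4 | ethyl (triphenylphosphoranylidene)acetate | CCOC(=O)C=P(c1ccccc1)(c1ccccc1)c1ccccc1 | starting material
5 | ethyl iodo(triphenylphosphoranylidene)acetate (not isolated) | CCOC(=O)C([I])=P(c1ccccc1)(c1ccccc1)c1ccccc1 | intermediate
6 | ethyl (2Z,5R)-2-iodo-5,9-dimethyl-5-(pinacolatoboryl)deca-2,8-dienoate | CC(C)=CCC[C@](C/C=C(\I)C(=O)OCC)(C)B1OC(C)(C)C(C)(C)O1 | intermediate
7 | (2Z,5R)-2-iodo-5,9-dimethyl-5-(pinacolatoboryl)deca-2,8-dien-1-ol | CC(C)=CCC[C@](C/C=C(\I)CO)(C)B1OC(C)(C)C(C)(C)O1 | intermediate
8 | fragment A, tert-butyldimethylsilyl ether of 7 (Z-iodoalkene, R boronate) | CC(C)=CCC[C@](C/C=C(\I)CO[Si](C)(C)C(C)(C)C)(C)B1OC(C)(C)C(C)(C)O1 | intermediate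
9 | (R)-glyceraldehyde acetonide, (4R)-2,2-dimethyl-1,3-dioxolane-4-carbaldehyde | O=C[C@@H]1OC(C)(C)OC1 | starting material
10 | 2-(triphenylphosphoranylidene)propanal | CC(C=O)=P(c1ccccc1)(c1ccccc1)c1ccccc1 | starting material
11 | (2E)-3-[(4S)-2,2-dimethyl-1,3-dioxolan-4-yl]-2-methylprop-2-enal | O=C/C(C)=C/[C@@H]1OC(C)(C)OC1 | intermediate
12 | trimethylsilylacetylene | C#C[Si](C)(C)C | starting material
13 | (3S,4E)-5-[(4S)-2,2-dimethyl-1,3-dioxolan-4-yl]-4-methyl-1-(trimethylsilyl)pent-4-en-1-yn-3-ol | C[Si](C)(C)C#C[C@@H](O)/C(C)=C/[C@@H]1OC(C)(C)OC1 | intermediate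
14 | 4-methoxybenzyl ether of 13 (not isolated) | C[Si](C)(C)C#C[C@@H](OCc1ccc(OC)cc1)/C(C)=C/[C@@H]1OC(C)(C)OC1 | intermediate
15 | (4S)-4-{(1E,3R)-3-[(4-methoxybenzyl)oxy]-2-methylpent-1-en-4-yn-1-yl}-2,2-dimethyl-1,3-dioxolane | C#C[C@@H](OCc1ccc(OC)cc1)/C(C)=C/[C@@H]1OC(C)(C)OC1 | intermediate
16 | (2S,3E,5R)-5-[(4-methoxybenzyl)oxy]-4-methylhept-3-en-6-yne-1,2-diol | C#C[C@@H](OCc1ccc(OC)cc1)/C(C)=C/[C@H](O)CO | intermediate
17 | (2S,3E,5R)-5-[(4-methoxybenzyl)oxy]-4-methyl-1-(triethylsilyloxy)hept-3-en-6-yn-2-ol | C#C[C@@H](OCc1ccc(OC)cc1)/C(C)=C/[C@H](O)CO[Si](CC)(CC)CC | intermediate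
18 | (1R)-1-{(2S,3S)-3-[(1R)-1-[(4-methoxybenzyl)oxy]prop-2-yn-1-yl]-3-methyloxiran-2-yl}-2-(triethylsilyloxy)ethan-1-ol | C#C[C@@H](OCc1ccc(OC)cc1)[C@]1(C)O[C@H]1[C@H](O)CO[Si](CC)(CC)CC | intermediate
19 | C7 tert-butyldimethylsilyl ether of 18 (C8 still a primary triethylsilyl ether) | C#C[C@@H](OCc1ccc(OC)cc1)[C@]1(C)O[C@H]1[C@H](O[Si](C)(C)C(C)(C)C)CO[Si](CC)(CC)CC | intermediate
20 | fragment B, C8 aldehyde (C4 R OPMB, C5 S, C6 S oxirane, C7 S OTBS, terminal alkyne C2–C3) | C#C[C@@H](OCc1ccc(OC)cc1)[C@]1(C)O[C@H]1[C@H](O[Si](C)(C)C(C)(C)C)C=O | intermediate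
21 | open-chain C8 allylic alcohol (both C8 epimers; C2–C3 alkyne, C4–C7 as in 20, Z C9=C10 with CH2OTBS on C9, C1 R boronate) | C#C[C@@H](OCc1ccc(OC)cc1)[C@]1(C)O[C@H]1[C@H](O[Si](C)(C)C(C)(C)C)C(O)/C(CO[Si](C)(C)C(C)(C)C)=C\C[C@](C)(CCC=C(C)C)B1OC(C)(C)C(C)(C)O1 | intermediate
22 | C8 trimethylsilyl ether of 21 | C#C[C@@H](OCc1ccc(OC)cc1)[C@]1(C)O[C@H]1[C@H](O[Si](C)(C)C(C)(C)C)C(O[Si](C)(C)C)/C(CO[Si](C)(C)C(C)(C)C)=C\C[C@](C)(CCC=C(C)C)B1OC(C)(C)C(C)(C)O1 | intermediate
23 | (E)-C2-alkenylzirconocene chloride from 22 (not isolated) | Cl[Zr](C1C=CC=C1)(C1C=CC=C1)/C=C/[C@@H](OCc1ccc(OC)cc1)[C@]1(C)O[C@H]1[C@H](O[Si](C)(C)C(C)(C)C)C(O[Si](C)(C)C)/C(CO[Si](C)(C)C(C)(C)C)=C\C[C@](C)(CCC=C(C)C)B1OC(C)(C)C(C)(C)O1 | intermediate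
24 | open-chain (E)-C2-iodoalkene C1-boronate | I/C=C/[C@@H](OCc1ccc(OC)cc1)[C@]1(C)O[C@H]1[C@H](O[Si](C)(C)C(C)(C)C)C(O[Si](C)(C)C)/C(CO[Si](C)(C)C(C)(C)C)=C\C[C@](C)(CCC=C(C)C)B1OC(C)(C)C(C)(C)O1 | intermediate
25 | (E)-C2-alkenyllithium from 24 (not isolated) | [Li]/C=C/[C@@H](OCc1ccc(OC)cc1)[C@]1(C)O[C@H]1[C@H](O[Si](C)(C)C(C)(C)C)C(O[Si](C)(C)C)/C(CO[Si](C)(C)C(C)(C)C)=C\C[C@](C)(CCC=C(C)C)B1OC(C)(C)C(C)(C)O1 | intermediate
26 | twelve-membered cyclic lithium alkenylboronate, boron between C1 and C2, E C2=C3 (not isolated) | [Li+].[B-]12(OC(C)(C)C(C)(C)O1)/C=C/[C@@H](OCc1ccc(OC)cc1)[C@]1(C)O[C@H]1[C@H](O[Si](C)(C)C(C)(C)C)C(O[Si](C)(C)C)/C(CO[Si](C)(C)C(C)(C)C)=C\C[C@]2(C)CCC=C(C)C | intermediate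
27 | eleven-membered C2-boryl C3-iodo carbocycle (not isolated; C2 and C3 left open because iodine may take either alkene face, and both isomers give the same Z-alkene) | CC(C)=CCC[C@]1(C)C(B2OC(C)(C)C(C)(C)O2)C([I])[C@@H](OCc2ccc(OC)cc2)[C@]2(C)O[C@H]2[C@H](O[Si](C)(C)C(C)(C)C)C(O[Si](C)(C)C)/C(CO[Si](C)(C)C(C)(C)C)=C\C1 | intermediate
28 | macrocyclic C8 trimethylsilyl ether (not isolated; C1 S, Z C2=C3) | CC(C)=CCC[C@]1(C)/C=C\[C@@H](OCc2ccc(OC)cc2)[C@]2(C)O[C@H]2[C@H](O[Si](C)(C)C(C)(C)C)C(O[Si](C)(C)C)/C(CO[Si](C)(C)C(C)(C)C)=C\C1 | intermediate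
29 | macrocyclic C8 alcohol (both C8 epimers; C1 S, Z C2=C3, C4 OPMB, C7 OTBS, C9 CH2OTBS) | CC(C)=CCC[C@]1(C)/C=C\[C@@H](OCc2ccc(OC)cc2)[C@]2(C)O[C@H]2[C@H](O[Si](C)(C)C(C)(C)C)C(O)/C(CO[Si](C)(C)C(C)(C)C)=C\C1 | intermediate
30 | macrocyclic C8 enone | CC(C)=CCC[C@]1(C)/C=C\[C@@H](OCc2ccc(OC)cc2)[C@]2(C)O[C@H]2[C@H](O[Si](C)(C)C(C)(C)C)C(=O)/C(CO[Si](C)(C)C(C)(C)C)=C\C1 | intermediate
31 | macrocyclic C4 alcohol | CC(C)=CCC[C@]1(C)/C=C\[C@@H](O)[C@]2(C)O[C@H]2[C@H](O[Si](C)(C)C(C)(C)C)C(=O)/C(CO[Si](C)(C)C(C)(C)C)=C\C1 | intermediate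
32 | 3-methylbut-2-enoyl chloride (senecioyl chloride) | CC(C)=CC(=O)Cl | starting material
33 | C4 senecioate bis(tert-butyldimethylsilyl ether) | CC(C)=CCC[C@]1(C)/C=C\[C@@H](OC(=O)C=C(C)C)[C@]2(C)O[C@H]2[C@H](O[Si](C)(C)C(C)(C)C)C(=O)/C(CO[Si](C)(C)C(C)(C)C)=C\C1 | intermediate
34 | CNP0163063.1 (C1 S, C4 R, C5 S, C6 S, C7 S; Z C2=C3, Z C9=C10) | CC(C)=CCC[C@]1(C)/C=C\[C@@H](OC(=O)C=C(C)C)[C@]2(C)O[C@H]2[C@H](O)C(=O)/C(CO)=C\C1 | target

## Step count and risks

Total step count: 21. Longest linear sequence: 16 steps (steps 6 to 21, from 9).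

**1. Step 17.**
- What may go wrong: intermolecular boronate formation (oligomerisation) may outrun closure of the twelve-membered ring, or the alkenyllithium may be protonated before it reaches boron.
- Fallback: it sets out from 19 and 8 and comes back at 29. The two bond formations are swapped, so that each is used in its established form.
- Hydrozirconation–iodination of 19 (Cp2Zr(H)Cl; I2) gives the C8-protected E-iodoalkene F1.
- Iodine–magnesium exchange (i-PrMgCl·LiCl, THF) gives the alkenylmagnesium chloride F2, which does not exchange with the iodoalkene of 8.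
- F2 is added to the boronate of 8 (THF–DMSO), followed by I2 and NaOMe. This intermolecular Zweifel olefination gives the open-chain Z-alkene F3 with C1 already quaternary.
- Swern oxidation of its primary triethylsilyl ether gives the iodo aldehyde F4.
- An intramolecular Nozaki–Hiyama–Kishi reaction (CrCl2, NiCl2 cat., DMSO–THF, high dilution) closes the eleven-membered ring at C8–C9 and gives 29.

**2. Step 1.**
- What may go wrong: the catalyst may discriminate poorly between the methyl group and the CH2 chain at the β-carbon, which erodes the enantiomeric purity of C1.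
- Fallback: it sets out from 1 and comes back at 2. It replaces catalyst control by an auxiliary whose diastereomers can be separated.
- Saponification (LiOH, THF–H2O) gives geranic acid F5.
- DCC/DMAP coupling with (S)-4-benzyloxazolidin-2-one gives the N-geranoyl imide F6.
- Copper-catalysed β-borylation with an achiral ligand (CuCl, NaOt-Bu, 1,2-bis(diphenylphosphino)benzene, B2pin2, MeOH) gives the β-boryl imide F7, freed from its C3 epimer by chromatography or crystallisation.
- Methanolysis (NaOMe, MeOH, 0 °C) releases the auxiliary and gives 2.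

**3. Step 11.**
- What may go wrong: facial selectivity may be poor if hydrogen-bond delivery from the C7 hydroxyl is overridden by the bulky C4 substituent.
- Fallback: it sets out from 17 and comes back at 19. It replaces substrate direction by reagent control.
- Silylation of 17 (TBSOTf, 2,6-lutidine) gives the fully protected enyne F8.
- Shi epoxidation with the L-fructose-derived ketone (Oxone, K2CO3, MeCN–dimethoxymethane–aq. buffer, 0 °C) delivers oxygen to the required face of the E-trisubstituted alkene and gives 19.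

## Further compounds

F1 | step 17 | C8-protected E-iodoalkene (C2 iodide, C4 OPMB, C5–C6 oxirane, C7 OTBS, C8 OTES) | I/C=C/[C@@H](OCc1ccc(OC)cc1)[C@]1(C)O[C@H]1[C@H](O[Si](C)(C)C(C)(C)C)CO[Si](CC)(CC)CC
F2 | step 17 | alkenylmagnesium chloride from F1 | Cl[Mg]/C=C/[C@@H](OCc1ccc(OC)cc1)[C@]1(C)O[C@H]1[C@H](O[Si](C)(C)C(C)(C)C)CO[Si](CC)(CC)CC
F3 | step 17 | open-chain Z-alkene (C1 S quaternary, Z C2=C3, C9 iodide, C8 OTES) | CC(C)=CCC[C@@](C)(C/C=C(\I)CO[Si](C)(C)C(C)(C)C)/C=C\[C@@H](OCc1ccc(OC)cc1)[C@]1(C)O[C@H]1[C@H](O[Si](C)(C)C(C)(C)C)CO[Si](CC)(CC)CC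
F4 | step 17 | iodo aldehyde (C8 aldehyde, C9 iodide) | CC(C)=CCC[C@@](C)(C/C=C(\I)CO[Si](C)(C)C(C)(C)C)/C=C\[C@@H](OCc1ccc(OC)cc1)[C@]1(C)O[C@H]1[C@H](O[Si](C)(C)C(C)(C)C)C=O
F5 | step 1 | geranic acid | CC(C)=CCC/C(C)=C/C(=O)O
F6 | step 1 | N-geranoyl imide of (S)-4-benzyloxazolidin-2-one | CC(C)=CCC/C(C)=C/C(=O)N1[C@@H](Cc2ccccc2)COC1=O
F7 | step 1 | β-boryl imide (3R boronate) | CC(C)=CCC[C@](CC(=O)N1[C@@H](Cc2ccccc2)COC1=O)(C)B1OC(C)(C)C(C)(C)O1
F8 | step 11 | fully protected enyne (C7 OTBS, C8 OTES, E C5=C6) | C#C[C@@H](OCc1ccc(OC)cc1)/C(C)=C/[C@H](O[Si](C)(C)C(C)(C)C)CO[Si](CC)(CC)CC
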